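The easy step is to count what a target costs: dissolved electrophile meets nucleophile, each target sets one acid free, and nucleophile can take that acid up, so a target can cost two nucleophiles.

| flask | solid electrophile | nucleophile | gas | time |
|---|---|---|---|---|
| Tuesday's | 0.050 M | 1.10 equiv | 4.1 mM (held) | 12 min |
| Thursday's | 0.050 M | 1.70 equiv | 4.1 mM (held) | 12 min |

- part of the solid electrophile that has reacted (what has only dissolved counts as not reacted) at the end, Tuesday's
- part of the solid electrophile that has reacted (what has only dissolved counts as not reacted) at the end, Thursday's
- what raising the equivalents of nucleophile from its lowest to its highest value here does to the part of the solid electrophile that has reacted (what has only dissolved counts as not reacted) (changes below 5 percentage points count as none) (it rises / it falls / no change)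

- solid electrophile is a solid; its amount is given per volume of the solution
- at the start none of free base is dissolved
- at the start none of the solid electrophile is in solution
- what has only dissolved of solid electrophile counts as not reacted
- run time (Tuesday's): 12 min

    electrophile + nucleophile → acid set free + target (k1 = 27 M⁻¹ min⁻¹)
    nucleophile + acid set free ⇌ protonated nucleophile, settled at all times (K2 = 300 M⁻¹)
    acid set free + free base ⇌ salt of the base (K3 = 420 M⁻¹, k3 = 35 M⁻¹ min⁻¹)
    gas ⇌ free base, rate k4*(csat - [free base]) (k4 = 2.9 min⁻¹, csat = 4.1 mM)
    solid electrophile ⇌ electrophile, rate k5*(cs5 - [electrophile]) while solid is left; crystals form when [electrophile] > cs5 (cs5 = 38 mM, k5 = 0.11 min⁻¹)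

I follow the rate as a fraction of the charge. At the start the solid feeds 0.0836 min⁻¹, so at that pace the charge takes 12.0 min. With nucleophile as charged on Tuesday, dissolved electrophile has a half-life of 0.47 min by its reaction with nucleophile alone, and because this is far shorter than the feeding time, dissolution is the rate-limiting step at first. The first slowing is small: electrophile standing in solution lowers Tuesday's feed by a factor of 0.931.

The second slowing grows. Acid set free lies 16 to one on the protonated side at Tuesday's start, so I let each target cost two nucleophiles and leave the free base out. The reaction rate then falls in step with free nucleophile and reaches zero at the reach, half the equivalents of nucleophile as a fraction of the charge: 55.0 % on Tuesday and 85.0 % on Thursday. On this count nucleophile is the limiting reagent. The feed arrives at these marks after 6.58 min on Tuesday and 10.2 min on Thursday, both inside the 12 min. I therefore commit to the two reaches, and so to a rise of 30 percentage points from Tuesday to Thursday.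

The forecast stands higher than my reckoning, at 79 % and 87 %, and its word on more nucleophile is it rises, holding that “protonation removes about one nucleophile per target formed”. The simulation gives 63.5 % for Tuesday and 79.1 % for Thursday, and with more nucleophile it rises, by 16 points.

The balance adds to the reach half of the difference between acid not held by nucleophile and nucleophile still free. At Tuesday's end, acid set free and salt of the base hold 28.6 % of the charge and free nucleophile 11.6 %, which gives 63.5 %. The neighbour of Thursday's with 0.420 equiv has a reach of 21.0 %; its acid set free and salt of the base hold 26.3 % and its free nucleophile 2.61 %, which gives 32.8 %, and that flask reads 32.8 %.

The rate constants are those of an exercise; the flask was simulated.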